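**Retrosynthetic overview**
1. Target 20 ← 19 (hydrogenolysis) ← 18 (methylation of O5) ← 17 (benzylation of O7 and O4′) ← 16 (global hydrogenolysis). O5 is told apart from O7 and O4′ by its hydrogen bond to C4=O.
2. 16 ← acid 14 by disconnection of C4–C4a: an intramolecular Friedel–Crafts acylation closes the pyranone ring C, the only ring made in the route (rings A and B are bought as arenes).
3. Feature: O1 is the oxygen para to the C6 methyl of the 2-methylphloroglucinol ring A. In the aryl ether precursor a mirror plane runs through O1 and the methyl group, so the two ortho carbons (future C4a and C8) are identical and closure can only give the 6-methyl chromone.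
4. 14 ← ester 13 ← phenol 5 + enol tosylate 12 (vinylic substitution at the future C2). 12 comes from 4-hydroxy-3,5-dimethoxyphenylacetic acid by esterification, benzylation, formylation and tosylation.
5. 5 ← 2-methylresorcinol by bis-etherification and C5–H borylation/oxidation. The ring A ethers are 4-methylbenzyl, not benzyl, so that the protecting groups offer the iridium catalyst no unhindered arene C–H.

Key step: step 9

Remark: the target has no stereocentre and no stereogenic double bond; it is achiral, so no enantiomer has to be selected.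
Remark: acrylates 11–15 are written as the Z isomers expected from the chelated enolate and from retentive substitution; the ring closure is expected not to depend on this geometry.

**Route**

Step 1
Reactants: 1 2-methylresorcinol; 2 4-methylbenzyl bromide
Product: 3 2-methyl-1,3-bis[(4-methylbenzyl)oxy]benzene
Conditions: 2 (2.2 equiv), K2CO3, DMF, 60 °C
Reagents that add atoms: 4-methylbenzyl bromide (2), Cc1ccc(CBr)cc1
Why: Williamson etherification of both phenols; 4-methylbenzyl is chosen over benzyl because each of its arene C–H bonds lies ortho to a substituent and should stay untouched in the sterically governed borylation of step 2, while the group is still removed by hydrogenolysis.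

Step 2
Reactants: 3 2-methyl-1,3-bis[(4-methylbenzyl)oxy]benzene
Product: 5 4-methyl-3,5-bis[(4-methylbenzyl)oxy]phenol, via pinacol arylboronate 4 (not isolated)
Conditions: [Ir(OMe)(cod)]2 (cat.), dtbpy (cat.), B2pin2 (0.6 equiv), THF, 65 °C; then aq. H2O2, NaOH, 0 °C → rt
Reagents that add atoms: bis(pinacolato)diboron, CC1(C)OB(OC1(C)C)B1OC(C)(C)C(C)(C)O1 (atoms in 4 only); hydrogen peroxide, OO
Why: Iridium-catalysed C–H borylation is sterically controlled and should select C5–H, the only arene C–H of 3 flanked by two hydrogens, and alkaline peroxide oxidation of the arylboronate (1,2-aryl shift from boron to oxygen) then places the hydroxyl, the future O1, on that carbon.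

Step 3
Reactants: 6 4-hydroxy-3,5-dimethoxyphenylacetic acid
Product: 7 methyl 2-(4-hydroxy-3,5-dimethoxyphenyl)acetate
Conditions: MeOH, cat. H2SO4, reflux
Reagents that add atoms: methanol, CO
Why: Fischer esterification of the carboxylic acid, which leaves the phenol free.

Step 4
Reactants: 7 methyl 2-(4-hydroxy-3,5-dimethoxyphenyl)acetate; 8 benzyl bromide
Product: 9 methyl 2-[4-(benzyloxy)-3,5-dimethoxyphenyl]acetate
Conditions: BnBr, K2CO3, DMF, rt → 50 °C
Reagents that add atoms: benzyl bromide (8), BrCc1ccccc1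
Why: Williamson etherification of the phenol under a weak base that should leave the methyl ester and its α-CH2 alone.

Step 5
Reactants: 9 methyl 2-[4-(benzyloxy)-3,5-dimethoxyphenyl]acetate; 10 methyl formate
Product: 11 methyl (Z)-2-[4-(benzyloxy)-3,5-dimethoxyphenyl]-3-hydroxyprop-2-enoate (enol form of the α-formyl ester)
Conditions: NaH, HCO2Me (excess), THF, 0 °C → rt; then dil. HCl
Reagents that add atoms: methyl formate (10), COC=O
Why: Crossed Claisen condensation with a non-enolisable formate, driven by deprotonation of the product to its stabilised enolate; the matching methyl ester and methyl formate exclude transesterification, and the product should rest as the hydrogen-bonded Z enol.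

Step 6
Reactants: 11 methyl (Z)-2-[4-(benzyloxy)-3,5-dimethoxyphenyl]-3-hydroxyprop-2-enoate
Product: 12 methyl (Z)-2-[4-(benzyloxy)-3,5-dimethoxyphenyl]-3-{[(4-methylphenyl)sulfonyl]oxy}prop-2-enoate
Conditions: TsCl, N-methylimidazole, LiOH, MeCN, 0 °C
Reagents that add atoms: p-toluenesulfonyl chloride, Cc1ccc(cc1)S(Cl)(=O)=O
Why: O-sulfonylation of the lithium-chelated enolate by the N-sulfonylimidazolium salt should fix the tosyloxy group cis to the ester (Z).

Step 7
Reactants: 5 4-methyl-3,5-bis[(4-methylbenzyl)oxy]phenol; 12 methyl (Z)-2-[4-(benzyloxy)-3,5-dimethoxyphenyl]-3-{[(4-methylphenyl)sulfonyl]oxy}prop-2-enoate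
Product: 13 methyl (Z)-3-{3,5-bis[(4-methylbenzyl)oxy]-4-methylphenoxy}-2-[4-(benzyloxy)-3,5-dimethoxyphenyl]prop-2-enoate
Conditions: Cs2CO3, MeCN, rt
Reagents that add atoms: none
Why: Nucleophilic vinylic substitution by addition–elimination: the unhindered phenoxide adds to the β-carbon of the acrylate and tosylate leaves from the ester enolate, with retention expected for a good nucleofuge; a share of E isomer would be carried on because step 9 should be stereoconvergent.

Step 8
Reactants: 13 methyl (Z)-3-{3,5-bis[(4-methylbenzyl)oxy]-4-methylphenoxy}-2-[4-(benzyloxy)-3,5-dimethoxyphenyl]prop-2-enoate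
Product: 14 (Z)-3-{3,5-bis[(4-methylbenzyl)oxy]-4-methylphenoxy}-2-[4-(benzyloxy)-3,5-dimethoxyphenyl]prop-2-enoic acid
Conditions: LiOH, THF–H2O, rt; then dil. HCl to pH 3
Reagents that add atoms: lithium hydroxide, [Li+].[OH-]
Why: Saponification at the ester carbonyl, as in the known hydrolysis of 3-aryloxyacrylates; alcohol co-solvent is left out so that no alkoxide can exchange with the aryloxy group at the β-carbon.

Step 9
Reactants: 14 (Z)-3-{3,5-bis[(4-methylbenzyl)oxy]-4-methylphenoxy}-2-[4-(benzyloxy)-3,5-dimethoxyphenyl]prop-2-enoic acid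
Product: 16 3-[4-(benzyloxy)-3,5-dimethoxyphenyl]-6-methyl-5,7-bis[(4-methylbenzyl)oxy]-4H-chromen-4-one, via mixed trifluoroacetic anhydride 15 (not isolated)
Conditions: (CF3CO)2O, CH2Cl2, 0 °C → rt
Reagents that add atoms: trifluoroacetic anhydride, O=C(OC(=O)C(F)(F)F)C(F)(F)F (atoms in 15 only)
Why: Trifluoroacetic anhydride turns the acid into the mixed anhydride 15, whose acyl carbon (free or incipient acylium, stabilised by the β-aryloxy oxygen) attacks the phenoxy ring at a carbon ortho to the ether oxygen, and loss of the proton from the σ-complex forms C4–C4a. The closest known reaction type is the Friedel–Crafts cyclisation of 3-aryloxyacrylic acids to chromones, with the trifluoroacetic anhydride closure of 2-aryloxybenzoic acids to xanthones as the model for the mild activation. The pyranone ring (O1, C2, C3, C4, C4a, C8a) closes in a 6-exo mode by electrophilic aromatic substitution, and no stereocentre is formed. The attacked carbon is ortho to one and para to the other 4-methylbenzyloxy group, so the ring should react without a metal Lewis acid, which is what should keep the three benzyl-type ethers in place. No regioselectivity is needed, because the mirror plane through O1 and the methyl group of the phenoxy ring makes both ortho carbons the same and only the 6-methyl chromone can form. The Z acid has carboxyl and aryloxy groups cis as the closure demands, and any E isomer should reach the same product because the Cα–Cβ bond of the acylium has single-bond character in its ketene–oxocarbenium resonance form.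

Step 10
Reactants: 16 3-[4-(benzyloxy)-3,5-dimethoxyphenyl]-6-methyl-5,7-bis[(4-methylbenzyl)oxy]-4H-chromen-4-one
Product: 17 5,7-dihydroxy-3-(4-hydroxy-3,5-dimethoxyphenyl)-6-methyl-4H-chromen-4-one
Conditions: H2 (1 atm), 10% Pd/C, THF–MeOH, rt
Reagents that add atoms: none
Why: Hydrogenolysis of the three benzylic C–O bonds over palladium, which should be faster than reduction of the conjugated C2=C3 bond of the chromone.

Step 11
Reactants: 17 5,7-dihydroxy-3-(4-hydroxy-3,5-dimethoxyphenyl)-6-methyl-4H-chromen-4-one; 8 benzyl bromide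
Product: 18 7-(benzyloxy)-3-[4-(benzyloxy)-3,5-dimethoxyphenyl]-5-hydroxy-6-methyl-4H-chromen-4-one
Conditions: BnBr (2.2 equiv), K2CO3, DMF, rt
Reagents that add atoms: benzyl bromide (8), BrCc1ccccc1
Why: Williamson etherification under weak base; the 5-OH is held in a hydrogen bond to C4=O and flanked by the C6 methyl, so only the 7- and 4′-phenoxides should be alkylated.

Step 12
Reactants: 18 7-(benzyloxy)-3-[4-(benzyloxy)-3,5-dimethoxyphenyl]-5-hydroxy-6-methyl-4H-chromen-4-one
Product: 19 7-(benzyloxy)-3-[4-(benzyloxy)-3,5-dimethoxyphenyl]-5-methoxy-6-methyl-4H-chromen-4-one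
Conditions: MeI (excess), K2CO3, DMF, 50 °C
Reagents that add atoms: iodomethane, CI
Why: Williamson O-methylation of the chelated 5-hydroxyl, the usual forcing alkylation of a chromone 5-OH once every other phenol is capped.

Step 13
Reactants: 19 7-(benzyloxy)-3-[4-(benzyloxy)-3,5-dimethoxyphenyl]-5-methoxy-6-methyl-4H-chromen-4-one
Product: 20 7-hydroxy-3-(4-hydroxy-3,5-dimethoxyphenyl)-5-methoxy-6-methyl-4H-chromen-4-one (target)
Conditions: H2 (1 atm), 10% Pd/C, THF–MeOH, rt
Reagents that add atoms: none
Why: Hydrogenolysis of the two benzyl ethers, which should leave the three aryl methyl ethers and the chromone untouched.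

**Compound list**
1 | 2-methylresorcinol | Cc1c(O)cccc1O | starting material
2 | 4-methylbenzyl bromide | Cc1ccc(CBr)cc1 | starting material
3 | 2-methyl-1,3-bis[(4-methylbenzyl)oxy]benzene | Cc1ccc(COc2cccc(OCc3ccc(C)cc3)c2C)cc1 | intermediate
4 | 2-{4-methyl-3,5-bis[(4-methylbenzyl)oxy]phenyl}-4,4,5,5-tetramethyl-1,3,2-dioxaborolane | Cc1ccc(COc2cc(B3OC(C)(C)C(C)(C)O3)cc(OCc3ccc(C)cc3)c2C)cc1 | intermediate (not isolated)
5 | 4-methyl-3,5-bis[(4-methylbenzyl)oxy]phenol | Cc1ccc(COc2cc(O)cc(OCc3ccc(C)cc3)c2C)cc1 | intermediate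
6 | 4-hydroxy-3,5-dimethoxyphenylacetic acid | COc1cc(CC(=O)O)cc(OC)c1O | starting material
7 | methyl 2-(4-hydroxy-3,5-dimethoxyphenyl)acetate | COC(=O)Cc1cc(OC)c(O)c(OC)c1 | intermediate
8 | benzyl bromide | BrCc1ccccc1 | starting material
9 | methyl 2-[4-(benzyloxy)-3,5-dimethoxyphenyl]acetate | COC(=O)Cc1cc(OC)c(OCc2ccccc2)c(OC)c1 | intermediate
10 | methyl formate | COC=O | starting material
11 | methyl (Z)-2-[4-(benzyloxy)-3,5-dimethoxyphenyl]-3-hydroxyprop-2-enoate | COC(=O)/C(=C\O)c1cc(OC)c(OCc2ccccc2)c(OC)c1 | intermediate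
12 | methyl (Z)-2-[4-(benzyloxy)-3,5-dimethoxyphenyl]-3-{[(4-methylphenyl)sulfonyl]oxy}prop-2-enoate | COC(=O)/C(=C\OS(=O)(=O)c1ccc(C)cc1)c1cc(OC)c(OCc2ccccc2)c(OC)c1 | intermediate
13 | methyl (Z)-3-{3,5-bis[(4-methylbenzyl)oxy]-4-methylphenoxy}-2-[4-(benzyloxy)-3,5-dimethoxyphenyl]prop-2-enoate | COC(=O)/C(=C\Oc1cc(OCc2ccc(C)cc2)c(C)c(OCc2ccc(C)cc2)c1)c1cc(OC)c(OCc2ccccc2)c(OC)c1 | intermediate
14 | (Z)-3-{3,5-bis[(4-methylbenzyl)oxy]-4-methylphenoxy}-2-[4-(benzyloxy)-3,5-dimethoxyphenyl]prop-2-enoic acid | OC(=O)/C(=C\Oc1cc(OCc2ccc(C)cc2)c(C)c(OCc2ccc(C)cc2)c1)c1cc(OC)c(OCc2ccccc2)c(OC)c1 | intermediate (key-step precursor)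
15 | (Z)-3-{3,5-bis[(4-methylbenzyl)oxy]-4-methylphenoxy}-2-[4-(benzyloxy)-3,5-dimethoxyphenyl]prop-2-enoic trifluoroacetic anhydride | O=C(OC(=O)C(F)(F)F)/C(=C\Oc1cc(OCc2ccc(C)cc2)c(C)c(OCc2ccc(C)cc2)c1)c1cc(OC)c(OCc2ccccc2)c(OC)c1 | intermediate (not isolated)
16 | 3-[4-(benzyloxy)-3,5-dimethoxyphenyl]-6-methyl-5,7-bis[(4-methylbenzyl)oxy]-4H-chromen-4-one | COc1cc(-c2coc3cc(OCc4ccc(C)cc4)c(C)c(OCc4ccc(C)cc4)c3c2=O)cc(OC)c1OCc1ccccc1 | intermediate (key-step product)
17 | 5,7-dihydroxy-3-(4-hydroxy-3,5-dimethoxyphenyl)-6-methyl-4H-chromen-4-one | COc1cc(-c2coc3cc(O)c(C)c(O)c3c2=O)cc(OC)c1O | intermediate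
18 | 7-(benzyloxy)-3-[4-(benzyloxy)-3,5-dimethoxyphenyl]-5-hydroxy-6-methyl-4H-chromen-4-one | COc1cc(-c2coc3cc(OCc4ccccc4)c(C)c(O)c3c2=O)cc(OC)c1OCc1ccccc1 | intermediate
19 | 7-(benzyloxy)-3-[4-(benzyloxy)-3,5-dimethoxyphenyl]-5-methoxy-6-methyl-4H-chromen-4-one | COc1cc(-c2coc3cc(OCc4ccccc4)c(C)c(OC)c3c2=O)cc(OC)c1OCc1ccccc1 | intermediate
20 | 7-hydroxy-3-(4-hydroxy-3,5-dimethoxyphenyl)-5-methoxy-6-methyl-4H-chromen-4-one | COc1cc(-c2coc3cc(O)c(C)c(OC)c3c2=O)cc(OC)c1O | target

**Step count**
Total: 13 steps. Longest linear sequence: 11 steps (6 → 20, steps 3–13); the ring A branch (steps 1–2) joins at step 7.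

**Steps most likely to fail**

Step 9 (key ring closure). The acyl cation is stabilised by the β-oxygen and may be too weak an electrophile under anhydride activation. The trifluoroacetic acid released may also cleave or shift 4-methylbenzyl groups on the electron-rich ring before closure; loss of the O5 group after closure would be harmless, since step 10 removes all of them.
The fallback sets out from ester 9 and phenol 5 and returns at 16. It makes the same C4–C4a bond on the same symmetric ring, but before the pyranone is closed.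
- Saponification of 9 (LiOH, THF–H2O) should give 2-[4-(benzyloxy)-3,5-dimethoxyphenyl]acetic acid F1.
- With trifluoroacetic anhydride in CH2Cl2 this forms 2-[4-(benzyloxy)-3,5-dimethoxyphenyl]acetic trifluoroacetic anhydride F2 in the flask, a much stronger acylating agent than 15.
- F2 should C-acylate phenol 5 at either of its two equivalent ortho carbons (intermolecular Friedel–Crafts acylation; O-acylated material is cleaved with K2CO3/MeOH on work-up) to give the deoxybenzoin 2-[4-(benzyloxy)-3,5-dimethoxyphenyl]-1-{2-hydroxy-5-methyl-4,6-bis[(4-methylbenzyl)oxy]phenyl}ethan-1-one F3.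
- Heating F3 with N,N-dimethylformamide dimethyl acetal in toluene should give the enaminone (E)-2-[4-(benzyloxy)-3,5-dimethoxyphenyl]-3-(dimethylamino)-1-{2-hydroxy-5-methyl-4,6-bis[(4-methylbenzyl)oxy]phenyl}prop-2-en-1-one F4, which closes to 16 by conjugate addition of the 2-hydroxyl and loss of dimethylamine.

Step 7 (vinylic substitution). The phenoxide may attack sulfur of the enol tosylate (sulfonyl transfer) or react through a ring carbon, and reversible addition may erode the alkene geometry.
The fallback sets out from enol 11 and returns at 13.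
- Oxalyl chloride with catalytic DMF in CH2Cl2 (Vilsmeier-type deoxychlorination of the enol) should give methyl (Z)-2-[4-(benzyloxy)-3,5-dimethoxyphenyl]-3-chloroprop-2-enoate F5 (geometry nominal).
- Phenol 5 with K2CO3 in DMF should then displace chloride at the β-carbon to give 13. A vinyl chloride offers no second electrophilic centre, so the transfer pathway is closed.

Step 11 (differentiation of the three hydroxyls). Alkylation may reach the chelated 5-OH or stop short at the 4′-OH, which is hindered by two methoxy groups.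
The fallback sets out from 16 and returns at the target 20, bypassing steps 10–13.
- MgBr2·OEt2 in toluene–Et2O should remove only the 4-methylbenzyl group on O5, through the six-membered magnesium chelate with C4=O and attack of bromide on the benzylic carbon. This gives 3-[4-(benzyloxy)-3,5-dimethoxyphenyl]-5-hydroxy-6-methyl-7-[(4-methylbenzyl)oxy]-4H-chromen-4-one F6.
- Methylation (MeI, K2CO3, DMF) should give 3-[4-(benzyloxy)-3,5-dimethoxyphenyl]-5-methoxy-6-methyl-7-[(4-methylbenzyl)oxy]-4H-chromen-4-one F7, and hydrogenolysis (H2, Pd/C) should give 20.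
- This is kept as the fallback and not the main line because the 4′-O-benzyl ether between two methoxy groups may also respond to the Lewis acid.

**Further compounds**
F1 | step 9 | 2-[4-(benzyloxy)-3,5-dimethoxyphenyl]acetic acid | COc1cc(CC(=O)O)cc(OC)c1OCc1ccccc1
F2 | step 9 | 2-[4-(benzyloxy)-3,5-dimethoxyphenyl]acetic trifluoroacetic anhydride | COc1cc(CC(=O)OC(=O)C(F)(F)F)cc(OC)c1OCc1ccccc1
F3 | step 9 | 2-[4-(benzyloxy)-3,5-dimethoxyphenyl]-1-{2-hydroxy-5-methyl-4,6-bis[(4-methylbenzyl)oxy]phenyl}ethan-1-one | COc1cc(CC(=O)c2c(O)cc(OCc3ccc(C)cc3)c(C)c2OCc2ccc(C)cc2)cc(OC)c1OCc1ccccc1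
F4 | step 9 | (E)-2-[4-(benzyloxy)-3,5-dimethoxyphenyl]-3-(dimethylamino)-1-{2-hydroxy-5-methyl-4,6-bis[(4-methylbenzyl)oxy]phenyl}prop-2-en-1-one | CN(C)/C=C(\c1cc(OC)c(OCc2ccccc2)c(OC)c1)C(=O)c1c(O)cc(OCc2ccc(C)cc2)c(C)c1OCc1ccc(C)cc1
F5 | step 7 | methyl (Z)-2-[4-(benzyloxy)-3,5-dimethoxyphenyl]-3-chloroprop-2-enoate | COC(=O)/C(=C\Cl)c1cc(OC)c(OCc2ccccc2)c(OC)c1
F6 | step 11 | 3-[4-(benzyloxy)-3,5-dimethoxyphenyl]-5-hydroxy-6-methyl-7-[(4-methylbenzyl)oxy]-4H-chromen-4-one | COc1cc(-c2coc3cc(OCc4ccc(C)cc4)c(C)c(O)c3c2=O)cc(OC)c1OCc1ccccc1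
F7 | step 11 | 3-[4-(benzyloxy)-3,5-dimethoxyphenyl]-5-methoxy-6-methyl-7-[(4-methylbenzyl)oxy]-4H-chromen-4-one | COc1cc(-c2coc3cc(OCc4ccc(C)cc4)c(C)c(OC)c3c2=O)cc(OC)c1OCc1ccccc1
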